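**Plan**

- Locants follow carotenoid numbering: ring A is the enone ring (C1–C6), ring B the hydroxylated ring (C1'–C6'), the chain runs C7–C15/C15'–C7'.
- Retrosynthetic cuts: O–Si at C3'; C10=C11 back to a C10≡C11 alkyne; C9–C10 together with the C6=C7/C8=C9 diene (C13 diketone + C27 alkyne); in the C27 half the retro double-bond pattern back to a C12 carbinol of a normal polyene, then C11–C12 (ethynyl), C11'=C12' (Wittig) and C6'–C7' (Stille).
- Forward order: ring B triflate from actinol, C15 alcohol, C15 Wittig salt, C25 aldehyde, C27 propargylic alcohol, 1,16-dehydration to the retro-enyne; union with racemic 3-oxo-α-ionone; semihydrogenation, cis–trans equilibration, desilylation. No ring is formed; both rings are bought.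
- Enabling feature: in ring A the C3 carbonyl is conjugated through C4=C5 to C6, so C6–H of the α-ionone-type partner is a vinylogous α-hydrogen and a leaving group at C9 is expelled through C7=C8. Adding the C10 nucleophile to the C9 ketone therefore forms C9–C10 and, by 1,4-elimination in the same flask, the C6=C7/C8=C9 diene of the retro chromophore.
- Stereochemistry: C3' comes from (4R,6R)-actinol and no bond to it is ever touched (R in the β-ring intermediates, S once C4' is sp2); double-bond geometry is settled by equilibration in step 12.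

Key step: step 10

Remark: the eliminations in steps 9 and 10 are not expected to control the geometry of the double bonds they create (C6'=C7', C12=C13, C6=C7, C8=C9); compounds 16, 21 and 22 are named and drawn as the E isomers and are carried as isomer mixtures that converge in step 12.

**Route**

Step 1
Reactants: 1 α-ionone (racemic)
Product: 2 3-oxo-α-ionone (racemic)
Conditions: t-BuOOH (70% aq.), CrO3 (cat.), CH2Cl2, rt
Reagents that add atoms: tert-butyl hydroperoxide, CC(C)(C)OO
Why: Chromium-catalysed allylic oxidation should convert the ring allylic methylene (C3) into the enone carbonyl; the C6 stereocentre stays racemic and is removed in step 10.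

Step 2
Reactants: 3 (4R,6R)-actinol
Product: 4 actinol tert-butyldimethylsilyl ether
Conditions: TBSCl, imidazole, DMF, rt
Reagents that add atoms: tert-butyldimethylsilyl chloride, CC(C)(C)[Si](C)(C)Cl
Why: Standard silylation of the secondary alcohol protects O3' through the organometallic steps and leaves both stereocentres untouched.

Step 3
Reactants: 4 actinol tert-butyldimethylsilyl ether
Product: 6 ring B enol triflate, via potassium enolate 5 (not isolated)
Conditions: KHMDS, THF, −78 °C; PhNTf2, −78 °C → rt
Reagents that add atoms: N-phenylbis(trifluoromethanesulfonimide), O=S(=O)(N(c1ccccc1)S(=O)(=O)C(F)(F)F)C(F)(F)F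
Why: The ketone can enolize only toward the methyl-bearing α-carbon (the other is quaternary), so enol triflate formation should give one tetrasubstituted triflate; the silyloxy stereocentre is untouched and the methyl-bearing one is deliberately destroyed.

Step 4
Reactants: 7 (2E)-3-methylpent-2-en-4-yn-1-ol
Product: 8 (2E,4E)-3-methyl-5-(tributylstannyl)penta-2,4-dien-1-ol
Conditions: Bu3SnH, PdCl2(PPh3)2 (cat.), THF, 0 °C
Reagents that add atoms: tributyltin hydride, CCCC[SnH](CCCC)CCCC
Why: Palladium-catalysed syn-hydrostannation of the terminal alkyne should place tin on the terminal carbon and give the (E)-vinylstannane; the minor internal regioisomer is removed by chromatography.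

Step 5
Reactants: 6 ring B enol triflate; 8 (2E,4E)-3-methyl-5-(tributylstannyl)penta-2,4-dien-1-ol
Product: 9 silylated C15 dienol
Conditions: Pd2(dba)3 (cat.), AsPh3, NMP, 60 °C
Reagents that add atoms: none
Why: Stille coupling of the hindered cyclohexenyl triflate with the dienylstannane (AsPh3 to speed transmetalation) should form the C6'–C7' bond with retention of alkene geometry.

Step 6
Reactants: 9 silylated C15 dienol
Product: 10 silylated C15 triphenylphosphonium bromide
Conditions: PPh3·HBr, CH2Cl2, 0 °C → rt
Reagents that add atoms: triphenylphosphine hydrobromide, [Br-].c1ccc(cc1)[PH+](c1ccccc1)c1ccccc1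
Why: The allylic alcohol ionizes and is captured by PPh3 at the primary terminus (classical allylic Wittig salt formation), which should be faster than cleavage of the secondary silyl ether in an aprotic medium.

Step 7
Reactants: 10 silylated C15 triphenylphosphonium bromide; 11 (2E,4E,6E)-2,7-dimethylocta-2,4,6-trienedial
Product: 13 silylated C25 aldehyde, via phosphonium ylide 12 (not isolated)
Conditions: NaOMe, MeOH/CH2Cl2, 0 °C → rt; 11 in excess (3 equiv)
Reagents that add atoms: none
Why: Wittig olefination of one aldehyde of the symmetrical dial forms C11'=C12'; its E/Z outcome does not matter because this bond becomes a single bond in step 9.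

Step 8
Reactants: 13 silylated C25 aldehyde; 14 ethynylmagnesium bromide
Product: 15 silylated C27 propargylic alcohol (both C12 epimers)
Conditions: THF, −30 → 0 °C; aq. NH4Cl
Reagents that add atoms: none
Why: 1,2-Addition of the alkynyl Grignard reagent to the polyenal installs C10 and C11 and the C12 hydroxyl that serves as leaving group in step 9; the new carbinol centre is inconsequential.

Step 9
Reactants: 15 silylated C27 propargylic alcohol
Product: 16 silylated C27 retro-enyne
Conditions: p-TsOH·H2O (cat.), 4 Å MS, CH2Cl2, 0 °C; Et3N quench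
Reagents that add atoms: none
Why: Acid ionizes the propargylic, polyene-conjugated C12 alcohol to a cation delocalized as far as C5', and loss of a C4' proton should give the fully conjugated retro-polyene (1,16-dehydration, the reaction type of the retinol → anhydroretinol conversion and a mirror of the presumed biogenetic retro shift); C3' is not involved and keeps its configuration, now designated S.

Step 10
Reactants: 16 silylated C27 retro-enyne; 2 3-oxo-α-ionone
Product: 21 10,11-didehydro-eschscholtzxanthone tert-butyldimethylsilyl ether, via lithium acetylide 17 (not isolated), via dichlorocerium acetylide 18 (not isolated), via cerium alkoxide 19 (not isolated), via tertiary acetate 20 (not isolated)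
Conditions: n-BuLi, THF, −78 °C; CeCl3, −78 °C; 2 (1.5 equiv); Ac2O (1.1 equiv), DMAP (cat.), −78 → 0 °C; DBU, 0 → 40 °C
Reagents that add atoms: none
Why: The weakly basic dichlorocerium acetylide 18 should add to the C9 methyl ketone of 2 and form the C9–C10 bond; after acetylation to 20, DBU removes C6–H (γ to the C3 enone) and the dienolate expels acetate from C9 through C7=C8 (vinylogous E1cB 1,4-elimination), which moves the double bonds to C6=C7 and C8=C9 and completes the retro chromophore in one flask. The closest known reaction types are the organocerium addition of alkynes to enolizable ketones and the 1,4-dehydration of 3-oxo-α-ionol to megastigmatrienones. No ring is closed and no stereocentre is created: the racemic C6 centre of 2 and the transient C9 carbinol centre are both destroyed, and the C3' centre is remote from every reacting site. The step needs site selectivity between the two ketones of 2 (the side-chain carbonyl is less hindered and more electrophilic than the β,β-disubstituted ring enone), suppression of enolization at the acidic C6–H (cerium), and elimination toward C6 and not toward the C9 methyl group (only C6–H is acidified by the ring enone, and only this path gives the fully conjugated trienone). The geometry of the new C6=C7 and C8=C9 bonds is not controlled here and is settled in step 12.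

Step 11
Reactants: 21 10,11-didehydro-eschscholtzxanthone tert-butyldimethylsilyl ether
Product: 22 (10Z)-eschscholtzxanthone tert-butyldimethylsilyl ether
Conditions: H2 (1 atm), Lindlar catalyst (Pd/CaCO3 poisoned with Pb(OAc)2), quinoline, EtOAc, rt
Reagents that add atoms: none
Why: Lindlar semihydrogenation (syn addition of H2) of the only triple bond should stop at the (10Z)-alkene, the standard way to reduce didehydro-carotenoids without touching the polyene or the enone.

Step 12
Reactants: 22 (10Z)-eschscholtzxanthone tert-butyldimethylsilyl ether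
Product: 23 all-E eschscholtzxanthone tert-butyldimethylsilyl ether
Conditions: I2 (cat.), CH2Cl2, rt, daylight; crystallization or preparative HPLC, other isomers returned to the equilibration
Reagents that add atoms: none
Why: Iodine-catalysed cis–trans equilibration (reversible iodine-atom addition) should convert the hindered (10Z) bond and the other stereolabile double bonds into the thermodynamic mixture, from which the all-E (6E,6'E) isomer is isolated.

Step 13
Reactants: 23 all-E eschscholtzxanthone tert-butyldimethylsilyl ether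
Product: 24 eschscholtzxanthone
Conditions: TBAF, AcOH, THF, 0 °C → rt, dark
Reagents that add atoms: none
Why: Fluoride cleaves the Si–O bond (AcOH buffer protects the sensitive polyene-allylic alcohol and the enone); no stereocentre or double bond is affected.

**Compound list**

1 | α-ionone, racemic (3E)-4-(2,6,6-trimethylcyclohex-2-en-1-yl)but-3-en-2-one | CC(=O)/C=C/C1C(C)=CCCC1(C)C | starting material
2 | 3-oxo-α-ionone, racemic 3,5,5-trimethyl-4-[(1E)-3-oxobut-1-en-1-yl]cyclohex-2-en-1-one | CC(=O)/C=C/C1C(C)=CC(=O)CC1(C)C | intermediate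
3 | (4R,6R)-4-hydroxy-2,2,6-trimethylcyclohexan-1-one (actinol) | O=C1C(C)(C)C[C@H](O)C[C@H]1C | starting material
4 | (4R,6R)-4-[(tert-butyldimethylsilyl)oxy]-2,2,6-trimethylcyclohexan-1-one | O=C1C(C)(C)C[C@H](O[Si](C)(C)C(C)(C)C)C[C@H]1C | intermediate
5 | potassium (4R)-4-[(tert-butyldimethylsilyl)oxy]-2,6,6-trimethylcyclohex-1-en-1-olate | [K+].[O-]C1=C(C)C[C@@H](O[Si](C)(C)C(C)(C)C)CC1(C)C | intermediate
6 | (4R)-4-[(tert-butyldimethylsilyl)oxy]-2,6,6-trimethylcyclohex-1-en-1-yl trifluoromethanesulfonate | FC(F)(F)S(=O)(=O)OC1=C(C)C[C@@H](O[Si](C)(C)C(C)(C)C)CC1(C)C | intermediate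
7 | (2E)-3-methylpent-2-en-4-yn-1-ol | OC/C=C(\C)C#C | starting material
8 | (2E,4E)-3-methyl-5-(tributylstannyl)penta-2,4-dien-1-ol | OC/C=C(C)/C=C/[Sn](CCCC)(CCCC)CCCC | intermediate
9 | (2E,4E)-5-[(4R)-4-[(tert-butyldimethylsilyl)oxy]-2,6,6-trimethylcyclohex-1-en-1-yl]-3-methylpenta-2,4-dien-1-ol | OC/C=C(C)/C=C/C1=C(C)C[C@@H](O[Si](C)(C)C(C)(C)C)CC1(C)C | intermediate
10 | [(2E,4E)-5-[(4R)-4-[(tert-butyldimethylsilyl)oxy]-2,6,6-trimethylcyclohex-1-en-1-yl]-3-methylpenta-2,4-dien-1-yl]triphenylphosphonium bromide | [Br-].C(/C=C(C)/C=C/C1=C(C)C[C@@H](O[Si](C)(C)C(C)(C)C)CC1(C)C)[P+](c1ccccc1)(c1ccccc1)c1ccccc1 | intermediate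
11 | (2E,4E,6E)-2,7-dimethylocta-2,4,6-trienedial | O=C/C(C)=C/C=C/C=C(\C)C=O | starting material
12 | phosphonium ylide derived from 10 (carbanion at the P-bound carbon) | [CH-](/C=C(C)/C=C/C1=C(C)C[C@@H](O[Si](C)(C)C(C)(C)C)CC1(C)C)[P+](c1ccccc1)(c1ccccc1)c1ccccc1 | intermediate
13 | (2E,4E,6E,8E,10E,12E)-13-[(4R)-4-[(tert-butyldimethylsilyl)oxy]-2,6,6-trimethylcyclohex-1-en-1-yl]-2,7,11-trimethyltrideca-2,4,6,8,10,12-hexaenal (C25 aldehyde, carbonyl = C12) | O=C/C(C)=C/C=C/C=C(C)/C=C/C=C(C)/C=C/C1=C(C)C[C@@H](O[Si](C)(C)C(C)(C)C)CC1(C)C | intermediate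
14 | ethynylmagnesium bromide | C#C[Mg]Br | starting material
15 | (4E,6E,8E,10E,12E,14E)-15-[(4R)-4-[(tert-butyldimethylsilyl)oxy]-2,6,6-trimethylcyclohex-1-en-1-yl]-4,9,13-trimethylpentadeca-4,6,8,10,12,14-hexaen-1-yn-3-ol (both carbinol epimers; carbinol = C12) | C#CC(O)/C(C)=C/C=C/C=C(C)/C=C/C=C(C)/C=C/C1=C(C)C[C@@H](O[Si](C)(C)C(C)(C)C)CC1(C)C | intermediate
16 | tert-butyldimethyl{[(1S,4E)-3,5,5-trimethyl-4-[(2E,4E,6E,8E,10E,12E)-3,7,12-trimethylpentadeca-2,4,6,8,10,12-hexaen-14-yn-1-ylidene]cyclohex-2-en-1-yl]oxy}silane (C27 retro-enyne, terminal alkyne = C10≡C11) | C#C/C=C(C)/C=C/C=C/C(C)=C/C=C/C(C)=C/C=C1/C(C)=C[C@@H](O[Si](C)(C)C(C)(C)C)CC1(C)C | intermediate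
17 | lithium acetylide of 16 (Li on C10) | [Li]C#C/C=C(C)/C=C/C=C/C(C)=C/C=C/C(C)=C/C=C1/C(C)=C[C@@H](O[Si](C)(C)C(C)(C)C)CC1(C)C | intermediate
18 | dichlorocerium acetylide of 16 (CeCl2 on C10) | Cl[Ce](Cl)C#C/C=C(C)/C=C/C=C/C(C)=C/C=C/C(C)=C/C=C1/C(C)=C[C@@H](O[Si](C)(C)C(C)(C)C)CC1(C)C | intermediate
19 | dichlorocerium alkoxide of the C9 adduct (C9 bears methyl, O–CeCl2, the (E)-C7=C8 vinyl link to the 3-oxo-α-ionone ring and the C10≡C11 alkynyl chain; C6 and C9 epimers) | CC(O[Ce](Cl)Cl)(/C=C/C1C(C)=CC(=O)CC1(C)C)C#C/C=C(C)/C=C/C=C/C(C)=C/C=C/C(C)=C/C=C2/C(C)=C[C@@H](O[Si](C)(C)C(C)(C)C)CC2(C)C | intermediate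
20 | C9 tertiary acetate of the adduct (as 19 with OAc in place of O–CeCl2) | CC(OC(C)=O)(/C=C/C1C(C)=CC(=O)CC1(C)C)C#C/C=C(C)/C=C/C=C/C(C)=C/C=C/C(C)=C/C=C2/C(C)=C[C@@H](O[Si](C)(C)C(C)(C)C)CC2(C)C | intermediate
21 | (3'S)-3'-[(tert-butyldimethylsilyl)oxy]-10,11,4',5'-tetradehydro-4,5'-retro-β,β-caroten-3-one (C10≡C11 alkyne; drawn 6E,8E,12E,6'E, other double bonds E) | CC1=CC(=O)CC(C)(C)\C1=C/C=C(C)/C#C/C=C(C)/C=C/C=C/C(C)=C/C=C/C(C)=C/C=C1/C(C)=C[C@@H](O[Si](C)(C)C(C)(C)C)CC1(C)C | intermediate
22 | (3'S,10Z)-3'-[(tert-butyldimethylsilyl)oxy]-4',5'-didehydro-4,5'-retro-β,β-caroten-3-one (10Z; other double bonds drawn E) | CC1=CC(=O)CC(C)(C)\C1=C/C=C(C)/C=C\C=C(C)\C=C\C=C\C(C)=C\C=C\C(C)=C\C=C1\C(C)=C[C@@H](O[Si](C)(C)C(C)(C)C)CC1(C)C | intermediate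
23 | (3'S,6E,6'E)-all-E-3'-[(tert-butyldimethylsilyl)oxy]-4',5'-didehydro-4,5'-retro-β,β-caroten-3-one | CC1=CC(=O)CC(C)(C)\C1=C/C=C(C)/C=C/C=C(C)/C=C/C=C/C(C)=C/C=C/C(C)=C/C=C1/C(C)=C[C@@H](O[Si](C)(C)C(C)(C)C)CC1(C)C | intermediate
24 | eschscholtzxanthone, (3'S,6E,6'E)-all-E-3'-hydroxy-4',5'-didehydro-4,5'-retro-β,β-caroten-3-one | CC1=CC(=O)CC(C)(C)\C1=C/C=C(C)/C=C/C=C(C)/C=C/C=C/C(C)=C/C=C/C(C)=C/C=C1/C(C)=C[C@@H](O)CC1(C)C | target

**Step count**

Total: 13 steps. Longest linear sequence: 11 steps (3 → 24 through steps 2, 3, 5, 6, 7, 8, 9, 10, 11, 12, 13).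

**Steps most likely to fail**

Step 10. The acetylide may take the acidic C6–H of 2 instead of adding, or add to the ring carbonyl. Acetate 20 may also ionize before deprotonation and lose a proton from the C9 methyl group. The fallback sets out from 2 and 16 and returns at 21. Deprotonation of 2 at C6 with KHMDS and O-sulfonylation of the extended enolate with PhNTf2 should give the retro dienyl triflate (2E,4E)-4-(2,6,6-trimethyl-4-oxocyclohex-2-en-1-ylidene)but-2-en-2-yl trifluoromethanesulfonate F1, which is separated from the ring-O triflate and from its geometric isomers at this small-molecule stage. Sonogashira coupling of F1 with alkyne 16 (Pd(PPh3)4, CuI, iPr2NH, THF, rt) then forms the same C9–C10 bond without carbonyl addition or elimination and gives 21.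

Step 9. The cation may lose a proton from a methyl group instead of C4', be captured by water, or the product may ionize a second time at its allylic silyl ether and lose the C3' oxygen. The fallback sets out from 15 and returns at 16. Appel bromination of 15 (CBr4, PPh3, 2,6-lutidine, CH2Cl2, −40 °C) should give the labile C12 bromide corresponding to 15 F2. This is treated without purification with DBU for a base-mediated 1,16-dehydrobromination with double-bond shift, so that neither Brønsted acid nor water is present when the allylic silyl ether of 16 is formed.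

Step 12. The iodine equilibration also isomerizes the exocyclic C6=C7 and C6'=C7' bonds, so the all-E isomer may be only a minor part of the equilibrium mixture and recycling may be slow. The fallback sets out from 16, uses the triflate F1 of the first fallback, and returns at 23, bypassing steps 10 to 12. Compound 16, purified as its all-E (6'E) isomer, is hydrozirconated with Cp2Zr(H)Cl to the (E)-alkenylzirconocene chloride of 16 F3 and transmetalated with ZnCl2 to the (E)-alkenylzinc chloride of 16 F4. Negishi coupling of F4 with geometrically pure F1 (Pd(PPh3)4, THF, rt) makes C10=C11 directly as the E alkene and transfers the (6E,8E) geometry of F1 with retention, so 23 is reached without semihydrogenation or equilibration.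

Further compounds
F1 | step 10 | (2E,4E)-4-(2,6,6-trimethyl-4-oxocyclohex-2-en-1-ylidene)but-2-en-2-yl trifluoromethanesulfonate | CC1=CC(=O)CC(C)(C)\C1=C/C=C(C)/OS(=O)(=O)C(F)(F)F
F2 | step 9 | C12 bromide corresponding to 15 (bromine in place of the hydroxyl, both epimers) | C#CC(Br)/C(C)=C/C=C/C=C(C)/C=C/C=C(C)/C=C/C1=C(C)C[C@@H](O[Si](C)(C)C(C)(C)C)CC1(C)C
F3 | step 12 | (E)-alkenylzirconocene chloride of 16 (Cp2ZrCl on C10) | Cl[Zr](C1C=CC=C1)(C1C=CC=C1)/C=C/C=C(C)/C=C/C=C/C(C)=C/C=C/C(C)=C/C=C2/C(C)=C[C@@H](O[Si](C)(C)C(C)(C)C)CC2(C)C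
F4 | step 12 | (E)-alkenylzinc chloride of 16 (ZnCl on C10) | Cl[Zn]/C=C/C=C(C)/C=C/C=C/C(C)=C/C=C/C(C)=C/C=C1/C(C)=C[C@@H](O[Si](C)(C)C(C)(C)C)CC1(C)C
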